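The trap in repeating this run is to read the flat end of the violet run, 59.3% at 15.0 min, as a catalyst that has died. A charge of 0.60 equiv of partner, the limiting reagent, allows 60.0% product, so watch the partner rather than the starting material.

common to all: starting material 0.050 M
- grey: partner 0.60 equiv; precatalyst 0.029 mol%; run made earlier
- violet: partner 0.60 equiv; precatalyst 0.12 mol%; run made earlier
- flask: partner 0.600 equiv; precatalyst 0.059 mol%

| run | time / min | product / % |
|---|---|---|
| grey | 1.33 | 5.1 |
| grey | 2.00 | 8.1 |
| grey | 3.00 | 14.0 |
| grey | 5.00 | 21.7 |
| grey | 10.0 | 35.9 |
| grey | 15.0 | 46.5 |
| violet | 2.50 | 35.8 |
| violet | 5.00 | 50.8 |
| violet | 8.00 | 56.6 |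
| violet | 10.0 | 60.7 |
| violet | 12.0 | 58.7 |
| violet | 15.0 | 59.3 |

(readings scatter by 1 percentage point)

* factor on the rate of making product when 30% of the starting material are converted if precatalyst is charged twice over
* factor on the rate when 30% of the starting material are converted if precatalyst is charged at 0.006 mol% instead

- what was read earlier has a scatter of 1 percentage point, one standard deviation
- steps under discussion: partner + free catalyst <-> catalyst intermediate A; starting material + catalyst intermediate A -> catalyst intermediate B; catalyst intermediate B -> free catalyst + product; precatalyst <-> free catalyst

The bench rule says that, with the same charges of starting material and partner, equal loading times time gives equal yield. One pair of readings fits it: grey shows 35.9% at 10.0 min and violet 35.8% at 2.50 min, a time ratio of 4.00 for a loading ratio of 4.14.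

My reckoning uses this rule. The mark, 30% conversion of the starting material, uses up half of the partner, so I carry T, the partner half-time of a flask, meaning the time in which its partner falls to half its charge. If the partner falls first-order, the grey point gives 7.60 min, and scaling by loading gives this flask T = 3.74 min. At the mark, with these same charges, the partner level is the same whatever the loading, so on this rule the rate follows the loading: I reckon a factor of 2.00 on doubling and 0.102 at the lower charge.

The rule's border is the span of the runs. Twice the flask's loading is 0.983 of the violet loading, so it lies inside that span. But 0.006 mol% is 0.207 of the grey loading, which is less than the loading of either run. A run there that reached its mark far from 36.7 min would speak against my factor and the forecast's alike.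

The forecast gives 1.96 for doubling and 0.108 for the lower charge, where I have 2.00 and 0.102, on this ground: “At fixed conversion the partner level is the same, so the rate scales with loading.”

The simulation gives 2.01 for doubling and 0.101 for the lower charge.

    partner + free catalyst ⇌ catalyst intermediate A (K = 190 L mol⁻¹, k = 24200 L mol⁻¹ min⁻¹)
    starting material + catalyst intermediate A → catalyst intermediate B (k = 17700 L mol⁻¹ min⁻¹)
    catalyst intermediate B → free catalyst + product (k = 1790 min⁻¹)
    precatalyst ⇌ free catalyst (K = 0.790, k = 2.46 min⁻¹)

In this flask the precatalyst holds 48.2% of the catalyst charged at 7.50 min. The flask reaches the mark at 3.78 min, against T of 3.74 min. With twice the precatalyst, half of T predicts 1.87 min, and that flask takes 2.01 min.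

(The readings are calculated for substances that don't exist; the scatter is artificial.)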